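The route rests on disconnecting the O1–C8a aryl ether bond of ring C. In ring A the two carbons that flank C4a, C5 and C8a, both bear oxygen, so a closure through a phenol would have to tell them apart. Here C8a carries bromine while the C5 oxygen is already in place as a MOM ether, so only one closure is possible. A palladium-catalysed intramolecular etherification forms the ring in one operation, and the (S)-carbinol becomes C2 unchanged. The precursor is an open chain on the 2-bromo-5-geranyl-4-methoxy-6-(methoxymethoxy)phenyl ring: a silyl-protected benzylic carbinol (the later C4 ketone), a methylene and a free (1S)-phenylcarbinol.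

Key step: step 7

Abbreviations: geranyl = (2E)-3,7-dimethylocta-2,6-dien-1-yl; MOM = methoxymethyl; TBS = tert-butyldimethylsilyl; Ar = 2-bromo-5-geranyl-4-methoxy-6-(methoxymethoxy)phenyl.

Remark: the aldol in step 4 forms the carbon that becomes C4 without stereocontrol and the oxidation in step 9 erases it, so compounds 11, 12 and 13 are each the pair of epimers at that carbon, (S) at the future C2 in both, handled as one material and drawn with that centre undefined.

Step 1
Reactants: 1 2-bromo-4,6-dimethoxybenzaldehyde
Product: 2 2-bromo-6-hydroxy-4-methoxybenzaldehyde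
Conditions: BCl3 (1.5 equiv), CH2Cl2, −78 → 0 °C; H2O work-up
Reagents that add atoms: none
Why: Chelation-controlled Lewis acid demethylation: BCl3 binds between the aldehyde oxygen and the neighbouring methoxy oxygen, so only the ether ortho to the formyl group is cleaved and the para methoxy group and the C–Br bond are left alone.

Step 2
Reactants: 2 2-bromo-6-hydroxy-4-methoxybenzaldehyde; 3 geranyl bromide
Product: 5 2-bromo-5-geranyl-6-hydroxy-4-methoxybenzaldehyde, via sodium phenoxide 4 (not isolated)
Conditions: NaH (1.05 equiv), toluene, 0 °C → rt; then 3 (1.2 equiv), rt → 60 °C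
Reagents that add atoms: none
Why: Ortho-selective C-allylation of a sodium phenoxide in a non-polar solvent: the tight ion pair in toluene steers the allylic bromide in an SN2 sense to the only free ortho carbon, which the adjacent methoxy group also activates, so the geranyl chain should arrive unrearranged and still (E).

Step 3
Reactants: 5 2-bromo-5-geranyl-6-hydroxy-4-methoxybenzaldehyde
Product: 6 2-bromo-5-geranyl-4-methoxy-6-(methoxymethoxy)benzaldehyde
Conditions: MOMCl (1.5 equiv), iPr2NEt (2.5 equiv), CH2Cl2, 0 → 40 °C
Reagents that add atoms: chloromethyl methyl ether, COCCl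
Why: Williamson-type O-alkylation of the hydrogen-bonded phenol with MOMCl and a hindered amine gives an acetal that tolerates the enolate, borane, carbonate and fluoride steps ahead and is removed by dilute acid at the end.

Step 4
Reactants: 6 2-bromo-5-geranyl-4-methoxy-6-(methoxymethoxy)benzaldehyde; 7 acetophenone
Product: 9 rac-3-Ar-3-hydroxy-1-phenylpropan-1-one, via lithium enolate 8 (not isolated)
Conditions: 7 (1.1 equiv), LiN(iPr)2 (1.1 equiv), THF, −78 °C; then 6, −78 °C; AcOH quench at −78 °C
Reagents that add atoms: none
Why: Directed aldol addition of the preformed lithium enolate to the non-enolisable aldehyde at −78 °C with a cold acidic quench, which should outrun retro-aldol and dehydration; the new carbinol centre forms without control, which is acceptable because it becomes the C4 carbonyl.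

Step 5
Reactants: 9 rac-3-Ar-3-hydroxy-1-phenylpropan-1-one
Product: 10 rac-3-Ar-3-(tert-butyldimethylsilyloxy)-1-phenylpropan-1-one
Conditions: TBSOTf (1.3 equiv), 2,6-lutidine (2.5 equiv), CH2Cl2, −78 °C
Reagents that add atoms: tert-butyldimethylsilyl trifluoromethanesulfonate, CC(C)(C)[Si](C)(C)OS(=O)(=O)C(F)(F)F
Why: Silylation of a hindered secondary alcohol with the silyl triflate and 2,6-lutidine at −78 °C is faster than enol silylation or attack on the MOM acetal, and it shuts off retro-aldol and dehydration and later keeps this oxygen away from palladium.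

Step 6
Reactants: 10 rac-3-Ar-3-(tert-butyldimethylsilyloxy)-1-phenylpropan-1-one
Product: 11 (1S,3RS)-3-Ar-3-(tert-butyldimethylsilyloxy)-1-phenylpropan-1-ol (both C3 epimers)
Conditions: (R)-Me-CBS oxazaborolidine [(R)-tetrahydro-1-methyl-3,3-diphenyl-1H,3H-pyrrolo[1,2-c][1,3,2]oxazaborole, C18H20BNO] (0.2 equiv), catecholborane (1.8 equiv), toluene, −78 °C; MeOH, then cold dilute aq. NaOH wash
Reagents that add atoms: none
Why: Corey–Bakshi–Shibata reduction: the (R)-oxazaborolidine binds the ketone with phenyl as the large group and delivers hydride to the Re face, so the (1S) carbinol (future C2) is set by reagent control in either enantiomer of 10, giving the (1S,3S) and (1S,3R) epimers as one material, while catecholborane at −78 °C should leave the trisubstituted geranyl alkenes untouched.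

Step 7
Reactants: 11 (1S,3RS)-3-Ar-3-(tert-butyldimethylsilyloxy)-1-phenylpropan-1-ol (both C3 epimers)
Product: 12 (2S,4RS)-4-(tert-butyldimethylsilyloxy)-6-geranyl-7-methoxy-5-(methoxymethoxy)-2-phenylchroman (both C4 epimers)
Conditions: Pd(OAc)2 (5 mol%), 2-(di-tert-butylphosphino)-1,1'-binaphthyl (6 mol%), Cs2CO3 (1.5 equiv), degassed toluene, 80 °C
Reagents that add atoms: none
Why: Zerovalent palladium, formed in the flask from Pd(OAc)2 and the phosphine, inserts into the C8a–Br bond, carbonate takes the proton of the coordinated C1 hydroxyl to give an arylpalladium alkoxide, and C–O reductive elimination from this seven-membered oxapalladacycle forms O1–C8a. The closest known reaction type is the Buchwald–Hartwig intramolecular etherification of aryl bromides with secondary alcohols, which gives 2-substituted chromans without loss of configuration. Ring C closes as a six-membered ring by ipso substitution at the arene carbon ortho to the three-atom tether, the oxygen taking the place of bromine. No stereocentre is created: the C2–O bond is never broken, so (S) is retained, and the silyloxy carbon is a spectator in either epimer, the (1S,3S) alcohol giving the (2S,4S) chroman and the (1S,3R) alcohol the (2S,4R) chroman. The step needs regioselectivity (O1 onto C8a and not C5), which the single bromine secures, and reductive elimination in preference to beta-hydride elimination, which the bulky electron-rich di-tert-butyl biaryl phosphine secures, while the silyl ether keeps the second oxygen off palladium and shuts out retro-aldol and dehydration.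

Step 8
Reactants: 12 (2S,4RS)-4-(tert-butyldimethylsilyloxy)-6-geranyl-7-methoxy-5-(methoxymethoxy)-2-phenylchroman (both C4 epimers)
Product: 13 (2S,4RS)-6-geranyl-7-methoxy-5-(methoxymethoxy)-2-phenylchroman-4-ol (both C4 epimers)
Conditions: Bu4NF (1.5 equiv), THF, 0 °C → rt; H2O work-up
Reagents that add atoms: none
Why: Fluoride-driven desilylation (formation of the strong Si–F bond) frees the benzylic alcohol under basic, non-ionising conditions that leave the acid-sensitive flavan-4-ol, the MOM acetal, the alkenes and C2 untouched.

Step 9
Reactants: 13 (2S,4RS)-6-geranyl-7-methoxy-5-(methoxymethoxy)-2-phenylchroman-4-ol (both C4 epimers)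
Product: 14 (2S)-6-geranyl-7-methoxy-5-(methoxymethoxy)-2-phenylchroman-4-one
Conditions: Dess–Martin periodinane (C13H13IO8, 1.5 equiv), NaHCO3, CH2Cl2, 0 °C → rt
Reagents that add atoms: none
Why: Dess–Martin oxidation under bicarbonate buffer converts both C4 epimers into the same ketone without acid or base strong enough to open ring C, so C2 should keep its configuration and the alkenes and the electron-rich arene are not attacked.

Step 10
Reactants: 14 (2S)-6-geranyl-7-methoxy-5-(methoxymethoxy)-2-phenylchroman-4-one
Product: 15 (2S)-6-geranylpinostrobin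
Conditions: 2 M aq. HCl, MeOH, rt (→ 40 °C only if slow)
Reagents that add atoms: none
Why: Acid-catalysed acetal exchange with methanol removes the MOM group, which the peri carbonyl makes especially labile, under conditions kept mild enough not to protonate the geranyl alkenes or to open the flavanone ring (the path to racemisation at C2), and the freed phenol is then held by its hydrogen bond to the C4 carbonyl.

Compound list

1 | 2-bromo-4,6-dimethoxybenzaldehyde | COc1cc(Br)c(C=O)c(OC)c1 | starting material
2 | 2-bromo-6-hydroxy-4-methoxybenzaldehyde | COc1cc(O)c(C=O)c(Br)c1 | intermediate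
3 | geranyl bromide, (2E)-1-bromo-3,7-dimethylocta-2,6-diene | BrC/C=C(\C)CCC=C(C)C | starting material
4 | sodium 3-bromo-2-formyl-5-methoxyphenolate | COc1cc([O-])c(C=O)c(Br)c1.[Na+] | intermediate
5 | 2-bromo-5-[(2E)-3,7-dimethylocta-2,6-dien-1-yl]-6-hydroxy-4-methoxybenzaldehyde | COc1cc(Br)c(C=O)c(O)c1C/C=C(\C)CCC=C(C)C | intermediate
6 | 2-bromo-5-[(2E)-3,7-dimethylocta-2,6-dien-1-yl]-4-methoxy-6-(methoxymethoxy)benzaldehyde | COc1cc(Br)c(C=O)c(OCOC)c1C/C=C(\C)CCC=C(C)C | intermediate
7 | acetophenone | CC(=O)c1ccccc1 | starting material
8 | lithium 1-phenylethen-1-olate | C=C([O-])c1ccccc1.[Li+] | intermediate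
9 | rac-3-[2-bromo-5-geranyl-4-methoxy-6-(methoxymethoxy)phenyl]-3-hydroxy-1-phenylpropan-1-one (racemate, carbinol centre left undefined in the SMILES) | COc1cc(Br)c(C(O)CC(=O)c2ccccc2)c(OCOC)c1C/C=C(\C)CCC=C(C)C | intermediate
10 | rac-3-[2-bromo-5-geranyl-4-methoxy-6-(methoxymethoxy)phenyl]-3-(tert-butyldimethylsilyloxy)-1-phenylpropan-1-one (racemate, silyloxy centre left undefined in the SMILES) | COc1cc(Br)c(C(O[Si](C)(C)C(C)(C)C)CC(=O)c2ccccc2)c(OCOC)c1C/C=C(\C)CCC=C(C)C | intermediate
11 | (1S,3RS)-3-[2-bromo-5-geranyl-4-methoxy-6-(methoxymethoxy)phenyl]-3-(tert-butyldimethylsilyloxy)-1-phenylpropan-1-ol (the (1S,3S) and (1S,3R) epimers together, silyloxy carbon left undefined in the SMILES) | COc1cc(Br)c(C(O[Si](C)(C)C(C)(C)C)C[C@H](O)c2ccccc2)c(OCOC)c1C/C=C(\C)CCC=C(C)C | intermediate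
12 | (2S,4RS)-4-(tert-butyldimethylsilyloxy)-6-geranyl-7-methoxy-5-(methoxymethoxy)-2-phenylchroman (the (2S,4S) and (2S,4R) epimers together, C4 left undefined in the SMILES) | COc1cc2c(c(OCOC)c1C/C=C(\C)CCC=C(C)C)C(O[Si](C)(C)C(C)(C)C)C[C@@H](c1ccccc1)O2 | intermediate
13 | (2S,4RS)-6-geranyl-7-methoxy-5-(methoxymethoxy)-2-phenylchroman-4-ol (the (2S,4S) and (2S,4R) epimers together, C4 left undefined in the SMILES) | COc1cc2c(c(OCOC)c1C/C=C(\C)CCC=C(C)C)C(O)C[C@@H](c1ccccc1)O2 | intermediate
14 | (2S)-6-geranyl-7-methoxy-5-(methoxymethoxy)-2-phenylchroman-4-one | COc1cc2c(c(OCOC)c1C/C=C(\C)CCC=C(C)C)C(=O)C[C@@H](c1ccccc1)O2 | intermediate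
15 | (2S)-6-geranyl-5-hydroxy-7-methoxy-2-phenylchroman-4-one, (2S)-6-geranylpinostrobin | COc1cc2c(c(O)c1C/C=C(\C)CCC=C(C)C)C(=O)C[C@@H](c1ccccc1)O2 | target

Total steps: 10. Longest linear sequence: 10 steps, from 1 to 15; 3 and 7 enter directly as purchased.

Steps most likely to fail

Step 7 (key step). Oxidative addition into the hindered, electron-rich C–Br bond may be slow. Beta-hydride elimination from the palladium alkoxide would oxidise the carbinol and remove the bromine. The silyl group could also migrate to the free carbinol oxygen under base. The fallback closes ring C at O1–C2 by Mitsunobu inversion, with the bromine still marking C8a as the oxygen-bearing carbon. It sets out from 10.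
- Reduction with the enantiomeric (S)-Me-CBS oxazaborolidine (C18H20BNO) and catecholborane in toluene at −78 °C should give the (1R,3RS)-bromo alcohol F1.
- Miyaura borylation (B2pin2, PdCl2(dppf), KOAc, 1,4-dioxane, 90 °C) should give the (1R,3RS)-pinacol boronate F2.
- Oxidation with NaBO3·4H2O in THF/H2O should give the (1R,3RS)-phenol F3.
- PPh3 and DIAD in THF at 0 °C should then displace the activated (1R) carbinol by the phenol oxygen with inversion to (2S), which comes back to the route at 12.

Step 2. Alkylation may take place on the phenoxide oxygen instead of carbon, or at the para carbon next to bromine, because the formyl group lowers the nucleophilicity of the ring. The fallback alkylates the more nucleophilic resorcinol dianion and methylates afterwards. It sets out from 1.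
- BBr3 (CH2Cl2, −78 °C → rt) should cleave both methyl ethers to 2-bromo-4,6-dihydroxybenzaldehyde F4.
- Geranyl bromide 3 in aqueous KOH at 0 °C should alkylate the carbon between the two phenoxide oxygens to give 2-bromo-5-geranyl-4,6-dihydroxybenzaldehyde F5.
- K2CO3 and one equivalent of MeI in acetone should methylate only the hydroxyl para to the aldehyde, since the ortho hydroxyl is held by its hydrogen bond. This comes back to the route at 5.

Step 6. Facial selectivity may erode because of the bulky beta-substituent, and the geranyl alkenes may be hydroborated if the reduction is sluggish. The fallback avoids borane altogether. It sets out from 10 and uses Noyori-type asymmetric transfer hydrogenation with RuCl[(S,S)-TsDPEN](p-cymene) in HCO2H/Et3N (5:2) at rt to 40 °C. This catalyst type reduces aryl ketones to the (S) carbinol and should not touch isolated alkenes, aryl bromides, silyl ethers or MOM acetals. It comes back to the route at 11 and makes no new compound.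

Further compounds

F1 | step 7 | (1R,3RS)-3-[2-bromo-5-geranyl-4-methoxy-6-(methoxymethoxy)phenyl]-3-(tert-butyldimethylsilyloxy)-1-phenylpropan-1-ol (both C3 epimers) | COc1cc(Br)c(C(O[Si](C)(C)C(C)(C)C)C[C@@H](O)c2ccccc2)c(OCOC)c1C/C=C(\C)CCC=C(C)C
F2 | step 7 | (1R,3RS)-3-[5-geranyl-4-methoxy-6-(methoxymethoxy)-2-(4,4,5,5-tetramethyl-1,3,2-dioxaborolan-2-yl)phenyl]-3-(tert-butyldimethylsilyloxy)-1-phenylpropan-1-ol (both C3 epimers) | COc1cc(B2OC(C)(C)C(C)(C)O2)c(C(O[Si](C)(C)C(C)(C)C)C[C@@H](O)c2ccccc2)c(OCOC)c1C/C=C(\C)CCC=C(C)C
F3 | step 7 | (1R,3RS)-3-[5-geranyl-2-hydroxy-4-methoxy-6-(methoxymethoxy)phenyl]-3-(tert-butyldimethylsilyloxy)-1-phenylpropan-1-ol (both C3 epimers) | COc1cc(O)c(C(O[Si](C)(C)C(C)(C)C)C[C@@H](O)c2ccccc2)c(OCOC)c1C/C=C(\C)CCC=C(C)C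
F4 | step 2 | 2-bromo-4,6-dihydroxybenzaldehyde | Oc1cc(Br)c(C=O)c(O)c1
F5 | step 2 | 2-bromo-5-[(2E)-3,7-dimethylocta-2,6-dien-1-yl]-4,6-dihydroxybenzaldehyde | Oc1cc(Br)c(C=O)c(O)c1C/C=C(\C)CCC=C(C)C
F0 | step 6 | none | none
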